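Readings and results were computed for substances that don't exist; the scatter is artificial.

The reagent left over late in a run is the concentration to follow here, and the ratio of target to starting material is read against it.

| flask | starting material | reagent | remark | time |
|---|---|---|---|---|
| spring | 0.75 M | 2.25 M (fed, over 50 s) | run made earlier; the fed solution adds 0.20 times the starting volume |  |
| dawn | 1.1 M | 2.25 M (fed, over 50 s) | run made earlier; the fed solution adds 0.20 times the starting volume |  |
| midnight | 1.5 M | 1.1 M (fed, over 50 s) | run made earlier; the fed solution adds 0.20 times the starting volume |  |
| flask | 1.5 M | 2.25 M (fed, over 50 s) | the fed solution adds 0.20 times the starting volume | 12 min |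

- spring (time / min: starting material / %, target / %): 0.500: 84.9, 8.5; 1.33: 51.2, 22.4; 2.50: 37.0, 20.5; 4.00: 30.8, 15.2; 6.00: 27.5, 14.4; 8.00: 24.8, 11.5
- dawn (time / min: starting material / %, target / %): 1.33: 51.2, 21.7; 2.50: 38.5, 18.6; 4.00: 30.7, 13.7; 5.00: 29.3, 12.7; 6.00: 27.4, 11.4; 8.00: 25.0, 10.3
- midnight (time / min: starting material / %, target / %): 0.500: 92.6, 4.0; 1.00: 78.7, 9.4; 2.00: 64.4, 11.3; 4.00: 53.5, 7.8; 8.00: 44.9, 5.9

(scatter of a reading: 0.5 percentage points)

- percentages count the starting material that a species holds: one side product counts as two
- every charge counts on the volume at the start, and the solution that is fed holds the whole dose
- on the list of suspects stand: starting material + reagent <-> target; starting material + reagent <-> isomer of the product; starting material + target -> side product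
- the reaction counts as stopped when no species that holds the starting material changes by six tenths of a point or more over the second half of the time

1. the state of affairs at 12 min: stopped, and by what, or still going (forward and back rates have come level / all of the starting material has reacted / it is still moving / the reagent has run out first)
2. share of the starting material used up at 12 min
3. target at 12 min, in percent of the starting material charged

At 8.00 min the spring run shows a ratio of 0.464, while the midnight run, with less reagent and more starting material charged, shows a lower 0.131 at 8.00 min. Target and isomer each take one reagent per starting material, and side product takes one for two, so with isomer and side product unread I assume an even split between these two kinds of use and count 0.750 reagent per starting material used. By that count 81.2% of the spring reagent stands free at that reading. Dividing the ratio by this share gives the full-charge ratio 0.571, the target per starting material expected if the whole reagent charge stood free, a pre-equilibrium ratio as read from the readings. The dawn run, with another charge of starting material, reads 0.568.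

The flask has the reagent charge and feed of those two runs, though more starting material, so I carry the same number over to it. Starting material in the spring and dawn runs stands about level, at 25.0% in the dawn run at 8.00 min, and I assume that level for the flask. At that level my count leaves the flask 62.5% of its reagent, and its ratio reckons to 0.357, or 8.92% target. One number is not enough, though: it gives the ratio and not the amount of starting material. The spring run still loses 2.7 percentage points of starting material between its last two readings, so I expect a flask still moving at 12 min, with somewhat less target than that reckoned share.

The forecast says it is still moving, with 77% used up and 8.5% target: “A still falls about 4 points between 6 and 12 min”.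

The state of the flask at 12 min is this: it is still moving, with 78.2% used up and 7.74% target. Over the second half of the time the largest change in the share of any species in the flask is 10 points. With 60% of its reagent free at 12 min, the full-charge ratio gives 0.343 for the flask, which stands at 0.355.

    starting material + reagent ⇌ target (K = 0.330 M⁻¹, k = 0.00710 M⁻¹ s⁻¹)
    starting material + reagent ⇌ isomer of the product (K = 1.20 M⁻¹, k = 0.00380 M⁻¹ s⁻¹)
    starting material + target → side product (k = 0.00550 M⁻¹ s⁻¹)

For a neighbour flask charged with 0.90 M of reagent, I scale the number down by its charge. With 37% of that reagent free and 46% starting material left in the neighbour at 12 min, the number gives 3.96% target; the computed value is 3.81%.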